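The target forms from substrate by way of the intermediate, so I count it as substrate lost minus what still waits as intermediate.

| flask | substrate | coupling partner | protic impurity | temperature | remark | time |
|---|---|---|---|---|---|---|
| Sunday's | 0.028 M | 0.027 M | 1.4 mM | 30 °C | run made earlier |  |
| Thursday's | 0.028 M | 0.043 M | 1.4 mM | 52 °C | run made earlier |  |
| Tuesday's | 0.028 M | 0.0196 M | 2.1 mM | 30 °C | run made earlier |  |
| north-west | 0.028 M | 0.0196 M | 1.40 mM | 60 °C |  | 5.0 min |
| south | 0.028 M | 0.0196 M | 1.40 mM | 20 °C |  | 5.0 min |
| south-east | 0.028 M | 0.0196 M | 1.40 mM |  | at 20 °C until 1.0 min, from then on at 60 °C | 5.0 min |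
| east | 0.028 M | 0.0196 M | 1.40 mM | 40 °C |  | 5.0 min |

| run | time / min | target / % | substrate / % |
|---|---|---|---|
| Sunday's | 4.00 | 0.9 | 98.6 |
| Sunday's | 6.00 | 0.7 | 98.0 |
| Sunday's | 12.0 | 2.2 | 95.6 |
| Thursday's | 0.250 | 1.2 | 98.3 |
| Thursday's | 0.500 | 1.1 | 97.3 |
| Thursday's | 1.33 | 4.2 | 92.9 |
| Thursday's | 3.00 | 11.7 | 85.3 |
| Tuesday's | 2.00 | 0 | 99.1 |
| Tuesday's | 4.00 | 0 | 98.2 |
| Tuesday's | 8.00 | 0.3 | 97.5 |
| Tuesday's | 12.0 | 2.2 | 96.2 |

(standard deviation of a reading: 0.5 percentage points)

- what may be going on: substrate -> intermediate; coupling partner + intermediate -> target; coupling partner + protic impurity -> quenched reagent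

1. the best flask by amount of target, in percent of the substrate charged; "all alike" if 1.5 percentage points covers them all (north-west / south / south-east / east / all alike)
2. amount of target at the end, in percent of the substrate charged, north-west
3. amount of target at the end, in percent of the substrate charged, south
4. amount of target at the end, in percent of the substrate charged, south-east
5. amount of target at the end, in percent of the substrate charged, east

The substrate's loss can be read in two flasks at 30 °C. After 12.0 min, Sunday's run has lost 4.40 % and Tuesday's 3.80 %, with a scatter of 0.5 percentage points. I read this as a rate of 0.00375 min⁻¹ from Sunday's run, and Tuesday's different partner and impurity charges leave no clear mark on it. Thursday's run at 52 °C reads 0.0530 min⁻¹. That gives the climb, the factor the first step gains from Sunday's temperature to Thursday's, 14.1, and I carry it to other temperatures as a power of the temperature gap.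

There are also two ways to the target, and they part. After 3.00 min, Thursday's run has lost 14.7 % of its substrate but shows 11.7 % target. The loss is the reading that overstates, since 3.00 % stands unaccounted for, which I take as waiting intermediate, a share of 20.4 % of the loss.

The loss is therefore a ceiling, and the waiting share is the correction. At 60 °C the climb gives 0.139 min⁻¹, so north-west's ceiling after 5.0 min is 50.1 %. The coupling partner is the limiting reagent, and after the impurity's toll it allows 65.0 %, which stands above that ceiling. South-east, counted from its change of temperature, has a ceiling of 42.6 %, east 6.06 % and south 0.561 %, so north-west has the highest ceiling. Taking Thursday's share off, I reckon north-west at 39.8 %.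

For north-west the forecast is lower than my figure: 37 % (31 % to 42 %), with 30 % for south-east, 2.7 % for east and 0.05 % for south, and north-west best. Its grounds begin with “Substrate loss is first order and independent of partner”.

The flasks give 35.6 % in north-west, 29.0 % in south-east, 2.71 % in east and 0.0601 % in south, and the best is north-west.

    substrate → intermediate (k = 0.00230 s⁻¹, Ea = 105 kJ mol⁻¹)
    coupling partner + intermediate → target (k = 0.880 L mol⁻¹ s⁻¹, Ea = 54.0 kJ mol⁻¹)
    coupling partner + protic impurity → quenched reagent (k = 2.80 L mol⁻¹ s⁻¹, Ea = 43.0 kJ mol⁻¹)
    (constants at 60 °C)

North-west has lost 49.8 % of its substrate at the end, against my ceiling of 50.1 %. It holds 14.2 % intermediate, a share of 28.5 % of the loss, which is above Thursday's 20.4 %. The south flask run at 45 °C instead gets a ceiling from the climb of 10.8 %. That neighbour has lost 10.9 % of its substrate and holds 5.95 % target beside 4.96 % intermediate.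

The numbers in the tables are simulated for substances that don't exist.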